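in all of them: free catalyst 0.084 mol%

| charge | substrate | partner | impurity | remark |
|---|---|---|---|---|
| Sunday's | 43 mM | 0.95 equiv | 12 µM | run made earlier |
| Monday's | 43 mM | 0.95 equiv | 46 µM | run made earlier |
| Tuesday's | 86 mM | 0.95 equiv | 23 µM | run made earlier |
| flask | 43 mM | 0.950 equiv | 23 µM |  |

| run | time / h | target / % | substrate / % |
|---|---|---|---|
| Sunday's | 0.417 | 6 | 80 |
| Sunday's | 0.667 | 14 | 70 |
| Sunday's | 1.00 | 18 | 64 |
| Sunday's | 2.00 | 39 | 41 |
| Sunday's | 3.00 | 49 | 27 |
| Sunday's | 5.00 | 65 | 13 |
| Monday's | 0.333 | 0 | 97 |
| Monday's | 1.00 | 1 | 98 |
| Monday's | 1.50 | 1 | 96 |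
| Monday's | 2.50 | 0 | 97 |
| Monday's | 4.00 | 0 | 95 |
| Monday's | 5.00 | 4 | 97 |
| Tuesday's | 1.00 | 42 | 43 |
| Tuesday's | 2.00 | 63 | 19 |
| Tuesday's | 3.00 | 74 | 10 |
| Tuesday's | 4.00 | 85 | 5 |
| Tuesday's | 5.00 | 88 | 3 |

(standard deviation of a reading: 1.5 percentage points)

- apparent order in partner when 10 % of the substrate are converted (percent change of the rate of making target for one percent more partner charged)
- apparent order in free catalyst when 10 % of the substrate are converted (percent change of the rate of making target for one percent more free catalyst charged)
- factor on the rate of making target when 10 % of the substrate are converted if free catalyst is charged twice over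



1. Slowness in these runs reads as the time constant of substrate decay: 2.24 h on Sunday's run and 1.18 h on Tuesday's. On Monday's run, substrate still reads 97 % after 5.00 h.

2. The quantity to carry is the surviving fraction, in the flask 0.363: one minus impurity over free catalyst charged, with one impurity taking one free catalyst. It is 0.668 on Sunday's run, 0.682 on Tuesday's and −0.274 on Monday's.

3. The symmetric point, impurity equal to charge, is the zero of this scale, and Monday's run lies below it. Tuesday's surviving catalyst is 2.04 times Sunday's, and its decay is 1.90 times quicker, so the reading is that rate follows surviving catalyst to the first power.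

4. Turned round: an order in free catalyst near one asks for a surviving fraction near one, and a dead flask asks for zero. This flask stands between, at 0.363. One percent more charge raises the survivors by the inverse of that fraction, so this reckoning commits to an order of 2.75. Charging twice over gives a factor of one plus the fraction, over the fraction: 3.75.

5. The forecast differs: 0.75 in partner, 0.75 in free catalyst and a factor of 1.25, on the ground “Target formation fits intermediate + partner, uncatalysed”.

    substrate + free catalyst ⇌ free catalyst + open intermediate (K = 2.30, k = 570 M⁻¹ min⁻¹)
    free catalyst + open intermediate ⇌ catalyst intermediate (K = 160 M⁻¹, k = 6600 M⁻¹ min⁻¹)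
    partner + catalyst intermediate → free catalyst + target (k = 430 M⁻¹ min⁻¹)
    free catalyst + impurity → spent catalyst (k = 41000 M⁻¹ min⁻¹)
    open intermediate → side product (k = 0.00630 min⁻¹)

The flask gives 0.71 in partner, where the forecast stands within tolerance, 2.9 in free catalyst and a factor of 3.85, both above the forecast. Target forms from partner + catalyst intermediate. The loss of free catalyst to impurity is the largest single effect on the order: with that step taken away, the order in free catalyst falls from 2.9 to 1.0. That remainder, against the 0.27 which the forecast amplified by 2.8, is where the two part. Monday's run, with a surviving fraction of −0.274, still read 97 % substrate after 5.00 h.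

The numbers in the tables come from a simulation on assumed constants; the scatter is artificial.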